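**Retrosynthetic overview**
1. Target 17 comes from its hydroquinone dimethyl ether 15 (oxidative demethylation, then quinone reduction). No ring is built: the arene is bought, and the dioxolanone in 8 to 10 only carries C10 temporarily.
2. C11–C12: chelate-controlled addition of homoprenylmagnesium bromide to the (R)-α-hydroxy methyl ketone 12 sets C11 from C10.
3. C8–C9 (key bond): visible-light nickel/photoredox decarboxylative allylation joins the (R)-malic acid-derived dioxolanone acid 8 to the allylic carbonate 6.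
4. 6 comes from SeO2 oxidation of the terminal E-methyl of geranyl arene 4, made by ortho-C-geranylation of 4-methoxy-2-methylphenol (both E-olefins are bought in geranyl bromide).

Chain carbons are numbered C1 (benzylic) to C16 as in the name of the target; the one assumption is that (R)-malic acid (D-malic acid) is bought as such.

**Step 1**
Reactants: 1 4-methoxy-2-methylphenol; 2 geranyl bromide [(2E)-1-bromo-3,7-dimethylocta-2,6-diene]
Product: 3 2-[(2E)-3,7-dimethylocta-2,6-dien-1-yl]-4-methoxy-6-methylphenol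
Conditions: NaH, toluene, 0 °C → rt; then 2, rt, 16 h
Reagents that add atoms: none
Why: In a non-polar solvent the tight sodium phenoxide ion pair is alkylated at carbon by the primary allylic bromide (ortho-selective SN2 C-allylation of a phenoxide), and because the para position carries OMe and one ortho position carries Me only C6 can react, with the E-olefin untouched.

**Step 2**
Reactants: 3 2-[(2E)-3,7-dimethylocta-2,6-dien-1-yl]-4-methoxy-6-methylphenol
Product: 4 1-[(2E)-3,7-dimethylocta-2,6-dien-1-yl]-2,5-dimethoxy-3-methylbenzene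
Conditions: MeI, K2CO3, DMF, rt
Reagents that add atoms: iodomethane, CI
Why: Williamson etherification of the hindered phenol gives a hydroquinone dimethyl ether that withstands the radical and organomagnesium steps to come.

**Step 3**
Reactants: 4 1-[(2E)-3,7-dimethylocta-2,6-dien-1-yl]-2,5-dimethoxy-3-methylbenzene
Product: 5 (2E,6E)-8-(2,5-dimethoxy-3-methylphenyl)-2,6-dimethylocta-2,6-dien-1-ol
Conditions: SeO2 (0.3 equiv), t-BuOOH, salicylic acid (cat.), CH2Cl2, rt
Reagents that add atoms: tert-butyl hydroperoxide, CC(C)(C)OO (terminal oxygen source, delivered through catalytic SeO2)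
Why: Riley-type SeO2 allylic oxidation (ene reaction, then 2,3-sigmatropic shift) hydroxylates the E-methyl of the terminal, least hindered gem-dimethyl olefin and gives the E-allylic alcohol.

**Step 4**
Reactants: 5 (2E,6E)-8-(2,5-dimethoxy-3-methylphenyl)-2,6-dimethylocta-2,6-dien-1-ol
Product: 6 (2E,6E)-8-(2,5-dimethoxy-3-methylphenyl)-2,6-dimethylocta-2,6-dien-1-yl methyl carbonate
Conditions: ClCO2Me, pyridine, CH2Cl2, 0 °C
Reagents that add atoms: methyl chloroformate, COC(=O)Cl
Why: Acylation of the primary allylic alcohol gives a carbonate that zerovalent nickel ionises readily but that the photocatalyst does not reduce directly.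

**Step 5**
Reactants: 7 (R)-malic acid
Product: 8 2-[(4R)-2,2-dimethyl-5-oxo-1,3-dioxolan-4-yl]acetic acid
Conditions: Me2C(OMe)2, pyridinium p-toluenesulfonate (cat.), rt
Reagents that add atoms: 2,2-dimethoxypropane, COC(C)(C)OC
Why: Acid-catalysed transacetalisation closes the five-membered dioxolanone selectively on the α-hydroxy acid half, leaving the β-carboxyl free and the bought stereocentre (future C10) untouched.

**Step 6**
Reactants: 8 2-[(4R)-2,2-dimethyl-5-oxo-1,3-dioxolan-4-yl]acetic acid (1.5 equiv); 6 (2E,6E)-8-(2,5-dimethoxy-3-methylphenyl)-2,6-dimethylocta-2,6-dien-1-yl methyl carbonate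
Product: 10 (5R)-5-[(3E,7E)-9-(2,5-dimethoxy-3-methylphenyl)-3,7-dimethylnona-3,7-dien-1-yl]-2,2-dimethyl-1,3-dioxolan-4-one, via N-hydroxyphthalimide ester 9 (not isolated)
Conditions: N-hydroxyphthalimide, N,N'-diisopropylcarbodiimide, 4-(dimethylamino)pyridine (cat.), N,N-dimethylacetamide, rt; then 6, NiBr2·(MeOCH2CH2OMe) (10 mol %), 4,4'-di-tert-butyl-2,2'-bipyridine (12 mol %), 2,4,5,6-tetra(carbazol-9-yl)isophthalonitrile (4CzIPN, 2 mol %), Hantzsch ester (diethyl 2,6-dimethyl-1,4-dihydropyridine-3,5-dicarboxylate, 1.5 equiv), degassed, 450 nm LEDs, rt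
Reagents that add atoms: none
Why: Proposed new method: a light-driven nickel/photoredox decarboxylative alkyl–allyl coupling in which photoreduced 4CzIPN fragments ester 9 to the primary C9 radical (C10, one carbon away, is untouched), zerovalent nickel–bipyridine ionises carbonate 6 to an allylnickel species, and radical capture gives a trivalent alkyl(allyl)nickel that should reductively eliminate at the unhindered CH2 terminus faster than syn–anti allyl isomerisation, so the C8–C9 bond forms linear with the E-olefin retained; the closest known reaction types are nickel/photoredox decarboxylative C(sp3)–C(sp3) coupling with alkyl halides and nickel-catalysed reductive allylation of alkyl halides with allylic carbonates, neither shown for a redox-active ester with a 2-methyl-substituted terpenoid allyl carbonate.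

**Step 7**
Reactants: 10 (5R)-5-[(3E,7E)-9-(2,5-dimethoxy-3-methylphenyl)-3,7-dimethylnona-3,7-dien-1-yl]-2,2-dimethyl-1,3-dioxolan-4-one
Product: 12 (3R,6E,10E)-12-(2,5-dimethoxy-3-methylphenyl)-3-hydroxy-6,10-dimethyldodeca-6,10-dien-2-one, via Weinreb amide 11 (not isolated)
Conditions: Me(MeO)NH·HCl (1.5 equiv) premixed with Me2CHMgCl (3.0 equiv), THF, −20 °C; then MeMgBr (4 equiv), −20 → 0 °C; cold aq. NH4Cl
Reagents that add atoms: methylmagnesium bromide, C[Mg]Br
Why: The chloromagnesium amide opens the activated lactone to the Weinreb amide (acetone is lost), and the stable magnesium chelate formed with MeMgBr collapses to the methyl ketone only on work-up (Weinreb ketone synthesis), so there is no over-addition and C10, held as its alkoxide, is not epimerised.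

**Step 8**
Reactants: 12 (3R,6E,10E)-12-(2,5-dimethoxy-3-methylphenyl)-3-hydroxy-6,10-dimethyldodeca-6,10-dien-2-one; 13 5-bromo-2-methylpent-2-ene
Product: 15 (2E,6E,10R,11R)-1-(2,5-dimethoxy-3-methylphenyl)-3,7,11,15-tetramethylhexadeca-2,6,14-triene-10,11-diol, via homoprenylmagnesium bromide 14 (not isolated)
Conditions: 13, Mg, THF, rt (gives 14, 3.5 equiv); then 12, THF, −78 → −20 °C; aq. NH4Cl
Reagents that add atoms: none
Why: Cram-chelate-controlled Grignard addition in which the magnesium alkoxide of the α-hydroxy ketone holds O10 and the carbonyl oxygen syn in a five-membered chelate and the homoprenyl group attacks from the face of the C10 hydrogen, which sets C11 as R (the syn-diol pattern of an E-olefin) under control of the bought C10 centre.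

**Step 9**
Reactants: 15 (2E,6E,10R,11R)-1-(2,5-dimethoxy-3-methylphenyl)-3,7,11,15-tetramethylhexadeca-2,6,14-triene-10,11-diol
Product: 17 2-[(2E,6E,10R,11R)-10,11-dihydroxy-3,7,11,15-tetramethylhexadeca-2,6,14-trien-1-yl]-6-methylbenzene-1,4-diol, via quinone 16 (not isolated)
Conditions: (NH4)2Ce(NO3)6 (2.5 equiv), MeCN/H2O 2:1, 0 °C, 10 min; then Et2O, aq. Na2S2O4, rt, under argon
Reagents that add atoms: water, O
Why: Oxidative demethylation of the hydroquinone dimethyl ether to the quinone (both quinone oxygens come from water) is expected to outrun glycol cleavage at 0 °C, and dithionite reduction of the quinone then gives the hydroquinone without touching the diol or the olefins.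

**Compound list**
1 | 4-methoxy-2-methylphenol | COc1ccc(O)c(C)c1 | starting material
2 | geranyl bromide, (2E)-1-bromo-3,7-dimethylocta-2,6-diene | CC(C)=CCC/C(C)=C/CBr | starting material
3 | 2-[(2E)-3,7-dimethylocta-2,6-dien-1-yl]-4-methoxy-6-methylphenol | CC(C)=CCC/C(C)=C/Cc1cc(OC)cc(C)c1O | intermediate
4 | 1-[(2E)-3,7-dimethylocta-2,6-dien-1-yl]-2,5-dimethoxy-3-methylbenzene | CC(C)=CCC/C(C)=C/Cc1cc(OC)cc(C)c1OC | intermediate
5 | (2E,6E)-8-(2,5-dimethoxy-3-methylphenyl)-2,6-dimethylocta-2,6-dien-1-ol | OC/C(C)=C/CC/C(C)=C/Cc1cc(OC)cc(C)c1OC | intermediate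
6 | (2E,6E)-8-(2,5-dimethoxy-3-methylphenyl)-2,6-dimethylocta-2,6-dien-1-yl methyl carbonate | COC(=O)OC/C(C)=C/CC/C(C)=C/Cc1cc(OC)cc(C)c1OC | intermediate
7 | (R)-malic acid | OC(=O)C[C@@H](O)C(=O)O | starting material
8 | 2-[(4R)-2,2-dimethyl-5-oxo-1,3-dioxolan-4-yl]acetic acid | CC1(C)O[C@H](CC(=O)O)C(=O)O1 | intermediate
9 | 1,3-dioxoisoindolin-2-yl 2-[(4R)-2,2-dimethyl-5-oxo-1,3-dioxolan-4-yl]acetate | CC1(C)O[C@H](CC(=O)ON2C(=O)c3ccccc3C2=O)C(=O)O1 | intermediate
10 | (5R)-5-[(3E,7E)-9-(2,5-dimethoxy-3-methylphenyl)-3,7-dimethylnona-3,7-dien-1-yl]-2,2-dimethyl-1,3-dioxolan-4-one | CC1(C)O[C@H](CC/C(C)=C/CC/C(C)=C/Cc2cc(OC)cc(C)c2OC)C(=O)O1 | intermediate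
11 | (2R,5E,9E)-11-(2,5-dimethoxy-3-methylphenyl)-2-hydroxy-N-methoxy-N,5,9-trimethylundeca-5,9-dienamide | CON(C)C(=O)[C@H](O)CC/C(C)=C/CC/C(C)=C/Cc1cc(OC)cc(C)c1OC | intermediate
12 | (3R,6E,10E)-12-(2,5-dimethoxy-3-methylphenyl)-3-hydroxy-6,10-dimethyldodeca-6,10-dien-2-one | CC(=O)[C@H](O)CC/C(C)=C/CC/C(C)=C/Cc1cc(OC)cc(C)c1OC | intermediate
13 | 5-bromo-2-methylpent-2-ene | CC(C)=CCCBr | starting material
14 | (4-methylpent-3-en-1-yl)magnesium bromide | CC(C)=CCC[Mg]Br | intermediate
15 | (2E,6E,10R,11R)-1-(2,5-dimethoxy-3-methylphenyl)-3,7,11,15-tetramethylhexadeca-2,6,14-triene-10,11-diol | CC(C)=CCC[C@@](C)(O)[C@H](O)CC/C(C)=C/CC/C(C)=C/Cc1cc(OC)cc(C)c1OC | intermediate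
16 | 2-[(2E,6E,10R,11R)-10,11-dihydroxy-3,7,11,15-tetramethylhexadeca-2,6,14-trien-1-yl]-6-methylcyclohexa-2,5-diene-1,4-dione | CC(C)=CCC[C@@](C)(O)[C@H](O)CC/C(C)=C/CC/C(C)=C/CC1=CC(=O)C=C(C)C1=O | intermediate
17 | 2-[(2E,6E,10R,11R)-10,11-dihydroxy-3,7,11,15-tetramethylhexadeca-2,6,14-trien-1-yl]-6-methylbenzene-1,4-diol | CC(C)=CCC[C@@](C)(O)[C@H](O)CC/C(C)=C/CC/C(C)=C/Cc1cc(O)cc(C)c1O | target

**Step count**
Total steps: 9. Longest linear sequence: 8 steps (1 → 3 → 4 → 5 → 6 → 10 → 12 → 15 → 17); step 5 is the one-step side branch.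

**Steps most likely to fail**

Step 6 (the proposed new coupling). The risks are loss of E-geometry through syn–anti isomerisation of the allylnickel, allyl homodimerisation, N-allylation of phthalimide anion, reduction of the C9 radical by Hantzsch ester, and β-alkoxide loss from the alkylnickel. The fallback uses known chemistry (Fráter–Seebach alkylation, then reductive decarboxylation); it sets out from 5 and comes back at 10. Alcohol 5 is converted with CBr4 and PPh3 (CH2Cl2, 0 °C) into 1-[(2E,6E)-8-bromo-3,7-dimethylocta-2,6-dien-1-yl]-2,5-dimethoxy-3-methylbenzene F1. Commercial diethyl (R)-malate F2 (the diethyl ester of 7) is doubly deprotonated with LiN(CHMe2)2 (2.1 equiv, THF, −78 → −20 °C) and alkylated by F1 at C3 by SN2 with the E-olefin retained, giving the anti-alkylated malate F3. LiOH in THF/H2O gives the diacid F4, and Me2C(OMe)2 with pyridinium p-toluenesulfonate closes the dioxolanone on the α-hydroxy acid half to give the dioxolanone acid F5. Its N-hydroxyphthalimide ester F6 (N-hydroxyphthalimide, N,N'-diisopropylcarbodiimide) is reduced with loss of CO2 (NiCl2·6H2O, 4,4'-di-tert-butyl-2,2'-bipyridine, Zn, PhSiH3). This removes the surplus carboxyl together with the auxiliary C9 centre and gives 10.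

Step 8 (enolisation of the methyl ketone or a low diastereomer ratio with the free α-hydroxy ketone). The fallback replaces magnesium-alkoxide control by ether-chelate control on a protected ketone; it sets out from 12 and comes back at 15. Ketone 12 is converted with MeOCH2Cl and (Me2CH)2NEt (CH2Cl2, 0 °C) into the methoxymethyl ether F7. Addition of 14 in THF at −78 °C under Cram–Still chelation gives the mono-protected diol F8. Me2BBr (CH2Cl2, −78 °C, then aq. NaHCO3) removes the acetal and gives 15.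

Step 9 (competing oxidative cleavage of the free 1,2-diol). The fallback masks the diol before the oxidation; it sets out from 15 and comes back at 16, from which the dithionite reduction of step 9 gives 17. Diol 15 is converted with Me2C(OMe)2 and pyridinium p-toluenesulfonate into the acetonide F9. (NH4)2Ce(NO3)6 in MeCN/H2O at 0 °C gives the quinone acetonide F10. 60% aq. AcOH at 40 °C then frees the diol at the quinone stage, where no chroman can form, to give 16.

**Further compounds**
F1 | step 6 | 1-[(2E,6E)-8-bromo-3,7-dimethylocta-2,6-dien-1-yl]-2,5-dimethoxy-3-methylbenzene | BrC/C(C)=C/CC/C(C)=C/Cc1cc(OC)cc(C)c1OC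
F2 | step 6 | diethyl (R)-malate | CCOC(=O)C[C@@H](O)C(=O)OCC
F3 | step 6 | diethyl (2R,3S)-3-[(2E,6E)-8-(2,5-dimethoxy-3-methylphenyl)-2,6-dimethylocta-2,6-dien-1-yl]-2-hydroxybutanedioate | CCOC(=O)[C@H](O)[C@H](C/C(C)=C/CC/C(C)=C/Cc1cc(OC)cc(C)c1OC)C(=O)OCC
F4 | step 6 | (2R,3S)-3-[(2E,6E)-8-(2,5-dimethoxy-3-methylphenyl)-2,6-dimethylocta-2,6-dien-1-yl]-2-hydroxybutanedioic acid | OC(=O)[C@H](O)[C@H](C/C(C)=C/CC/C(C)=C/Cc1cc(OC)cc(C)c1OC)C(=O)O
F5 | step 6 | (2S,4E,8E)-10-(2,5-dimethoxy-3-methylphenyl)-2-[(4R)-2,2-dimethyl-5-oxo-1,3-dioxolan-4-yl]-4,8-dimethyldeca-4,8-dienoic acid | CC1(C)O[C@H]([C@H](C/C(C)=C/CC/C(C)=C/Cc2cc(OC)cc(C)c2OC)C(=O)O)C(=O)O1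
F6 | step 6 | 1,3-dioxoisoindolin-2-yl (2S,4E,8E)-10-(2,5-dimethoxy-3-methylphenyl)-2-[(4R)-2,2-dimethyl-5-oxo-1,3-dioxolan-4-yl]-4,8-dimethyldeca-4,8-dienoate | CC1(C)O[C@H]([C@H](C/C(C)=C/CC/C(C)=C/Cc2cc(OC)cc(C)c2OC)C(=O)ON2C(=O)c3ccccc3C2=O)C(=O)O1
F7 | step 8 | (3R,6E,10E)-12-(2,5-dimethoxy-3-methylphenyl)-3-(methoxymethoxy)-6,10-dimethyldodeca-6,10-dien-2-one | CC(=O)[C@H](OCOC)CC/C(C)=C/CC/C(C)=C/Cc1cc(OC)cc(C)c1OC
F8 | step 8 | (2E,6E,10R,11R)-1-(2,5-dimethoxy-3-methylphenyl)-10-(methoxymethoxy)-3,7,11,15-tetramethylhexadeca-2,6,14-trien-11-ol | CC(C)=CCC[C@@](C)(O)[C@H](OCOC)CC/C(C)=C/CC/C(C)=C/Cc1cc(OC)cc(C)c1OC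
F9 | step 9 | (4R,5R)-4-[(3E,7E)-9-(2,5-dimethoxy-3-methylphenyl)-3,7-dimethylnona-3,7-dien-1-yl]-2,2,5-trimethyl-5-(4-methylpent-3-en-1-yl)-1,3-dioxolane | CC(C)=CCC[C@@]1(C)OC(C)(C)O[C@@H]1CC/C(C)=C/CC/C(C)=C/Cc2cc(OC)cc(C)c2OC
F10 | step 9 | 2-{(2E,6E)-3,7-dimethyl-9-[(4R,5R)-2,2,5-trimethyl-5-(4-methylpent-3-en-1-yl)-1,3-dioxolan-4-yl]nona-2,6-dien-1-yl}-6-methylcyclohexa-2,5-diene-1,4-dione | CC(C)=CCC[C@@]1(C)OC(C)(C)O[C@@H]1CC/C(C)=C/CC/C(C)=C/CC2=CC(=O)C=C(C)C2=O
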